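**Assumptions.** The SMILES corresponds to (2R,3R,6S)-2-methyl-6-(13-oxotetradecyl)piperidin-3-yl acetate, with all three ring substituents cis. Boc-D-alaninal and hexadecane-2,15-dione are taken as purchasable. The route is designed from known reaction classes and has not been run; the selectivities quoted are expectations.

## Retrosynthetic overview

1. Remove the O-acetyl group: the target comes from (−)-spectaline by O-selective acetylation of the protonated amino alcohol.
2. Open the piperidine (the only ring, formed late) at N–C6: intramolecular reductive amination of an N-Boc amino γ-hydroxy diketone, which sets C6 cis.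
3. Disconnect C4–C5: a threo N-Boc amino epoxide (C2–C4) is opened by the terminal azaenolate of hexadecane-2,15-dione bis(dimethylhydrazone), which supplies C5, C6 and the whole side chain.
4. The threo epoxide comes from NH-directed epoxidation of the Boc-allylamine made by methylenation of Boc-D-alaninal (C2 from D-alanine; C3 by substrate control).

## Route

**Step 1**
Reactants: 1, Boc-D-alaninal, tert-butyl N-[(2R)-1-oxopropan-2-yl]carbamate
Product: 2, tert-butyl N-[(2R)-but-3-en-2-yl]carbamate
Conditions: Ph3PCH3Br (2.2 equiv), KHMDS (2.1 equiv), THF, −78 °C → rt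
Reagents that add atoms: methyltriphenylphosphonium bromide, C[P+](c1ccccc1)(c1ccccc1)c1ccccc1.[Br-] (supplies the CH2)
Why: Wittig methylenation with a salt-free, non-stabilised ylide at low temperature converts CHO to CH=CH2 without epimerising the α-centre (the excess ylide takes the carbamate N–H), so the D-alanine centre becomes C2 (R) of the target.

**Step 2**
Reactants: 2
Product: 3, tert-butyl N-[(1R)-1-[(2S)-oxiran-2-yl]ethyl]carbamate (threo epoxide)
Conditions: mCPBA (2 equiv), CH2Cl2, 0 °C → rt, 48 h; minor erythro epoxide removed by chromatography
Reagents that add atoms: mCPBA, O=C(OO)c1cccc(Cl)c1 (supplies O)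
Why: Carbamate N–H-directed (Henbest-type) peracid epoxidation, in which the peracid hydrogen-bonds to NHBoc in the conformer with the allylic C–H eclipsing the alkene and delivers oxygen syn to nitrogen, giving the threo epoxide (expected roughly 5–10:1) and setting C3.

**Step 3**
Reactants: 4, hexadecane-2,15-dione
Product: 5, hexadecane-2,15-dione bis(N,N-dimethylhydrazone)
Conditions: Me2NNH2 (6 equiv), AcOH (cat.), EtOH, reflux; concentrate
Reagents that add atoms: 1,1-dimethylhydrazine, CN(C)N
Why: Hydrazone condensation turns both methyl ketones into Corey–Enders azaenolate precursors that lithiate only at the terminal CH3 and cannot self-aldolise.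

**Step 4**
Reactants: 5 (3.5 equiv) and 3 (1 equiv)
Product: 6, tert-butyl N-[(2R,3R)-3-hydroxy-6,19-dioxoicosan-2-yl]carbamate
Conditions: (i) 5, LDA (3.5 equiv), THF, 0 °C, 1 h; then 3, 0 °C → rt, 12 h; (ii) sat. aq. oxalic acid, Et2O, rt (the intermediate bis-hydrazone carbinol is not isolated; recovered 4 is recycled)
Reagents that add atoms: water, O (supplies the two ketone oxygens on hydrazone hydrolysis)
Why: Corey–Enders azaenolate alkylation, in which the terminal CH2–Li carbon opens the epoxide by SN2 at its unsubstituted CH2 (one equivalent of base is consumed by NHBoc), forming C4–C5 without touching C2 or C3, while excess symmetrical 5 favours mono-alkylation and mild acid unmasks both ketones with Boc intact.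

**Step 5**
Reactants: 6
Product: 7, (−)-spectaline, (2R,3R,6S)-2-methyl-6-(13-oxotetradecyl)piperidin-3-ol
Conditions: (i) 4 M HCl/dioxane, 0 °C → rt; evaporate; (ii) NaOAc (1.5 equiv), H2 (1 atm), 10% Pd/C, MeOH, rt; aq. NH3 work-up
Reagents that add atoms: none
Why: Boc removal followed by intramolecular reductive amination, in which the free amine condenses only with the δ-ketone (six-membered cyclic imine) and hydrogen adds to C6 from the face opposite the cis 2-Me/3-OH pair, giving the 2,6-cis (all-cis) piperidine and setting C6 (S); the remote methyl ketone is not reduced by Pd/C at 1 atm.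

**Step 6**
Reactants: 7
Product: 8, (−)-3-O-acetylspectaline, (2R,3R,6S)-2-methyl-6-(13-oxotetradecyl)piperidin-3-yl acetate
Conditions: AcCl (5 equiv), CF3CO2H, 0 °C → rt, 2 h; evaporate; cold sat. aq. NaHCO3/CH2Cl2 (store as the hydrochloride if kept)
Reagents that add atoms: acetyl chloride, CC(=O)Cl
Why: Chemoselective O-acylation of an amino alcohol under acidic conditions, where the fully protonated piperidine nitrogen is non-nucleophilic so only the C3 hydroxyl is acetylated, with retention at C3 and the ketone unaffected.

## Compound list

1 | Boc-D-alaninal, tert-butyl N-[(2R)-1-oxopropan-2-yl]carbamate | C[C@@H](NC(=O)OC(C)(C)C)C=O | starting material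
2 | tert-butyl N-[(2R)-but-3-en-2-yl]carbamate | C[C@@H](NC(=O)OC(C)(C)C)C=C | intermediate
3 | tert-butyl N-[(1R)-1-[(2S)-oxiran-2-yl]ethyl]carbamate | C[C@@H](NC(=O)OC(C)(C)C)[C@H]1CO1 | intermediate
4 | hexadecane-2,15-dione | CC(=O)CCCCCCCCCCCCC(C)=O | starting material
5 | hexadecane-2,15-dione bis(N,N-dimethylhydrazone) | CN(C)N=C(C)CCCCCCCCCCCCC(C)=NN(C)C | intermediate
6 | tert-butyl N-[(2R,3R)-3-hydroxy-6,19-dioxoicosan-2-yl]carbamate | C[C@@H](NC(=O)OC(C)(C)C)[C@H](O)CCC(=O)CCCCCCCCCCCCC(C)=O | intermediate
7 | (−)-spectaline, (2R,3R,6S)-2-methyl-6-(13-oxotetradecyl)piperidin-3-ol | CC(=O)CCCCCCCCCCCC[C@H]1CC[C@@H](O)[C@@H](C)N1 | intermediate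
8 | (−)-3-O-acetylspectaline, (2R,3R,6S)-2-methyl-6-(13-oxotetradecyl)piperidin-3-yl acetate | CC(=O)CCCCCCCCCCCC[C@H]1CC[C@@H](OC(C)=O)[C@@H](C)N1 | target

## Summary

Total steps: 6.
Longest linear sequence: 5 steps (1 → 2 → 3 → 6 → 7 → 8); the one-step preparation of 5 is the convergent branch.

Three steps most likely to fail, each with a fallback that changes the approach:

1. **Step 2 (threo selectivity with a small methyl substituent; slow terminal alkene).** Fallback: set C3 by Felkin-controlled ketone reduction instead of directed epoxidation. D-alanine → N,N-dibenzyl benzyl ester → chloromethyl ketone (ICH2Cl/MeLi) → NaBH4 (syn chlorohydrin) → base gives the N,N-dibenzyl threo epoxide. The benzyl groups are then removed in the same hydrogenation (Pd(OH)2) that closes the ring.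

2. **Step 4 (azaenolate opening of an NH-carbamate epoxide; bis-alkylation; possible attack of the carbamate on the epoxide).** Fallback: change the C–C bond-forming event to olefin cross-metathesis. Homologate epoxide 3 to the syn allylic alcohol with dimethylsulfonium methylide and couple it with heptadec-1-ene-3,16-dione (from 13-oxotetradecanoyl chloride and vinyltributylstannane) using Hoveyda–Grubbs II. The same acid/H2–Pd/C sequence then reduces the alkene and closes the ring.

3. **Step 6 (competing N-acetylation, O→N acyl shift on neutralisation, or enol acetate formation at the ketone).** Fallback: use a protecting-group sequence instead of protonation control. Trap 7 as the N-Cbz carbamate (CbzCl, aq. Na2CO3), acetylate the alcohol (Ac2O, DMAP), then remove Cbz by neutral hydrogenolysis (H2, Pd/C), which leaves the acetate and ketone intact.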